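**Retrosynthetic overview**

1. Feature (benzofuran numbering; unit 1 carries the styryl group at C6; unit 2, primed, is bonded through C6′ to C3): C2 and C2′ each bear a 4-hydroxyphenyl ring and the ether oxygen O1 or O1′. Each is therefore the exocyclic carbon of a latent para-quinone methide. C3a and C3a′ each lie between two interchangeable oxygen-bearing carbons (C4/C7a and C4′/C7a′).
2. Endgame: seven acetates are removed last, and the C6–vinyl bond comes from a Mizoroki–Heck coupling of a C6 triflate with 4-acetoxystyrene.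
3. Key disconnection: O1–C2 and O1′–C2′ are cut together. This opens both dihydrofuran rings to a seco-polyphenol in which C2 and C2′ are CH2 groups and C3 and C3′ are the only stereocentres.
4. The C2–aryl and C2′–aryl bonds go back to a diacid (twofold nickel-catalysed decarboxylative arylation) and the diacid to a bis(chroman-2-one). C3′–aryl and then C3–C6′ come from two rhodium-catalysed asymmetric 1,4-additions to coumarins made from 5,7-dihydroxycoumarin.
5. Ring order: both lactone rings come with the purchased coumarin and are opened in step 9. The two dihydrofuran rings are the only rings built, and they close together in step 17.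

Key step: step 17

Assumption on the sense of induction: with simple coumarins, Rh/(R)-SEGPHOS gives (R)-4-arylchroman-2-ones, and the priority order at C4 is the same here, so the (S)-ligand is used for the (4S)-products. If the sense were reversed, the (R)-ligand would be used in steps 5 and 8.

Assumption on supply: [3,5-bis(benzyloxy)phenyl]boronic acid is taken to be a catalogue compound.

Design remarks:
- The C6 oxygen travels as a MOM ether and becomes the triflate only after the nickel step. An aryl triflate would not survive K2CO3/MeOH, LiOH, or low-valent nickel with an arylzinc reagent.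
- The terminal resorcinol is carried as benzyl ethers, which fall in the same BCl3 step as the others. No boron tribromide is then needed once the acid-labile 2-(4-hydroxyphenyl)dihydrofuran rings and the stilbene exist. The key-step precursor is therefore an octaphenol.

**Route**

Step 1
Reactants: 1 5,7-dihydroxycoumarin
Product: 2 5-hydroxy-7-(methoxymethoxy)-2H-chromen-2-one
Conditions: MOMCl (1.0 equiv), iPr2NEt (1.1 equiv), DMF, 0 °C
Reagents that add atoms: chloromethyl methyl ether (MOMCl), COCCl
Why: Selective Williamson-type O-alkylation: the 7-OH is para to C4a, is the stronger vinylogous acid and lacks the peri contact with C4–H that hinders the 5-OH, so it should react first, and one equivalent of reagent plus chromatographic removal of the 5-isomer and the bis-ether secures one regioisomer.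

Step 2
Reactants: 2 5-hydroxy-7-(methoxymethoxy)-2H-chromen-2-one
Product: 3 5-(benzyloxy)-7-(methoxymethoxy)-2H-chromen-2-one
Conditions: BnBr, K2CO3, DMF, rt
Reagents that add atoms: benzyl bromide, BrCc1ccccc1
Why: Williamson etherification of the only remaining phenol, under conditions that leave the coumarin lactone and the MOM acetal intact.

Step 3
Reactants: 3 5-(benzyloxy)-7-(methoxymethoxy)-2H-chromen-2-one (part of the material)
Product: 4 5-(benzyloxy)-7-hydroxy-2H-chromen-2-one
Conditions: conc. HCl (cat.), MeOH, 50 °C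
Reagents that add atoms: none
Why: Acid-catalysed acetal exchange passes the methoxymethyl group to methanol, while the benzyl ether and the coumarin are inert to dilute acid.

Step 4
Reactants: 4 5-(benzyloxy)-7-hydroxy-2H-chromen-2-one
Product: 5 5-(benzyloxy)-2-oxo-2H-chromen-7-yl trifluoromethanesulfonate
Conditions: Tf2O, pyridine, CH2Cl2, 0 °C
Reagents that add atoms: triflic anhydride, O=S(=O)(OS(=O)(=O)C(F)(F)F)C(F)(F)F
Why: O-sulfonylation of the single free phenol gives a coumarin that is a stronger Michael acceptor and carries the handle for the later borylation.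

Step 5
Reactants: 5 5-(benzyloxy)-2-oxo-2H-chromen-7-yl trifluoromethanesulfonate; 6 [3,5-bis(benzyloxy)phenyl]boronic acid
Product: 7 (4S)-5-(benzyloxy)-4-[3,5-bis(benzyloxy)phenyl]-2-oxochroman-7-yl trifluoromethanesulfonate
Conditions: Rh(acac)(C2H4)2 (3 mol%), (S)-SEGPHOS (3.3 mol%), 6 (4 equiv), dioxane/H2O (10:1), 60 °C
Reagents that add atoms: none
Why: Hayashi–Miyaura asymmetric 1,4-addition: the aryl–rhodium species held by (S)-SEGPHOS inserts the C3=C4 bond from one face and water protonates the rhodium enolate, which sets C4 (the later C3′) as S under catalyst control, and the aryl triflate is inert to monovalent rhodium.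

Step 6
Reactants: 7 (4S)-chromanone triflate
Product: 8 (4S)-5-(benzyloxy)-4-[3,5-bis(benzyloxy)phenyl]-7-(4,4,5,5-tetramethyl-1,3,2-dioxaborolan-2-yl)chroman-2-one
Conditions: B2pin2, PdCl2(dppf) (5 mol%), dppf (5 mol%), KOAc, dioxane, 80 °C
Reagents that add atoms: bis(pinacolato)diboron, CC1(C)OB(OC1(C)C)B1OC(C)(C)C(C)(C)O1
Why: Miyaura borylation of an unhindered aryl triflate, in which acetate is too weak a base to open the lactone or to disturb the C4 stereocentre.

Step 7
Reactants: 8 (4S)-chromanone pinacol boronate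
Product: 9 {(4S)-5-(benzyloxy)-4-[3,5-bis(benzyloxy)phenyl]-2-oxochroman-7-yl}boronic acid
Conditions: NaIO4, NH4OAc, acetone/H2O, rt
Reagents that add atoms: water, O
Why: Oxidative cleavage of the pinacol released by hydrolysis pulls the boronate equilibrium to the free boronic acid at near-neutral pH, which gives a partner that transmetalates to rhodium without a base that would open the lactone.

Step 8
Reactants: 9 (4S)-chromanone boronic acid; 3 5-(benzyloxy)-7-(methoxymethoxy)-2H-chromen-2-one
Product: 10 (4S)-5-(benzyloxy)-4-{(4S)-5-(benzyloxy)-4-[3,5-bis(benzyloxy)phenyl]-2-oxochroman-7-yl}-7-(methoxymethoxy)chroman-2-one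
Conditions: Rh(acac)(C2H4)2 (5 mol%), (S)-SEGPHOS (5.5 mol%), 3 (3 equiv, excess recovered), dioxane/H2O (10:1), 60 °C, slow addition of 9
Reagents that add atoms: none
Why: Second Hayashi–Miyaura 1,4-addition, which forms C3–C6′ and sets the new C4 (the later C3) as S under catalyst control since the existing centre is remote, with the cheap coumarin in excess so that insertion can compete with hydrolysis of the aryl–rhodium species.

Step 9
Reactants: 10 bis(chroman-2-one)
Product: 11 methyl (3S)-3-[2,6-bis(benzyloxy)-4-(methoxymethoxy)phenyl]-3-{3,5-bis(benzyloxy)-4-[(1S)-1-[3,5-bis(benzyloxy)phenyl]-3-methoxy-3-oxopropyl]phenyl}propanoate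
Conditions: BnBr, K2CO3, MeOH/acetone, reflux
Reagents that add atoms: methanol, CO; benzyl bromide, BrCc1ccccc1
Why: Carbonate-mediated methanolysis opens both aryl lactones and Williamson benzylation traps each freed phenoxide irreversibly, which stops re-lactonisation and makes the two oxygens beside C3a (and beside C3a′) equivalent.

Step 10
Reactants: 11 dimethyl diester
Product: 12 the corresponding (S,S)-diacid
Conditions: LiOH, THF/MeOH/H2O, 50 °C; then dilute aq. HCl to pH 3, 0 °C
Reagents that add atoms: lithium hydroxide (its oxygen ends in the carboxyl groups), [Li+].[OH-]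
Why: Saponification of two unhindered methyl esters, with ethers, acetal and the non-acidic β-stereocentres unaffected and a brief cold acidification that spares the MOM group.

Step 11
Reactants: 12 (S,S)-diacid
Product: 13 the bis(1,3-dioxoisoindolin-2-yl) diester of 12 (bis redox-active ester)
Conditions: N-hydroxyphthalimide, N,N′-diisopropylcarbodiimide, DMAP (cat.), CH2Cl2, rt
Reagents that add atoms: N-hydroxyphthalimide, O=C1c2ccccc2C(=O)N1O
Why: Steglich-type carbodiimide esterification turns both acids into isolable N-acyloxyphthalimides that accept one electron readily.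

Step 12
Reactants: 14 1-(benzyloxy)-4-bromobenzene
Product: 16 4-(benzyloxy)phenylzinc chloride as a THF solution holding LiCl, via 4-(benzyloxy)phenylmagnesium bromide 15 (not isolated)
Conditions: Mg, LiCl, THF, rt; then ZnCl2, THF, 0 °C to rt
Reagents that add atoms: zinc dichloride, Cl[Zn]Cl; magnesium, [Mg] (held only in 15)
Why: LiCl-assisted Grignard formation followed by transmetalation to zinc gives the mild aryl donor required by the nickel coupling.

Step 13
Reactants: 13 bis redox-active ester; 16 4-(benzyloxy)phenylzinc chloride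
Product: 17 2-[(1S)-1-{3,5-bis(benzyloxy)-4-[(1S)-1-[3,5-bis(benzyloxy)phenyl]-2-[4-(benzyloxy)phenyl]ethyl]phenyl}-2-[4-(benzyloxy)phenyl]ethyl]-1,3-bis(benzyloxy)-5-(methoxymethoxy)benzene
Conditions: NiCl2(dme) (40 mol%), 4,4′-di-tert-butyl-2,2′-bipyridine (80 mol%), 16 (6 equiv), THF/DMF, rt
Reagents that add atoms: none
Why: Nickel-catalysed decarboxylative Negishi-type arylation of redox-active esters: low-valent nickel reduces each N-acyloxyphthalimide by one electron, CO2 and phthalimide anion leave, and aryl–nickel captures the primary C2 (C2′) radical before reductive elimination, which leaves C3 and C3′ untouched, and the high nickel loading is chosen to make that capture fast.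

Step 14
Reactants: 17 octabenzyl MOM ether
Product: 18 the corresponding C6 phenol (3,5-bis(benzyloxy)-4-substituted phenol, C3 and C3′ both S)
Conditions: aq. HCl (cat.), THF/MeOH, 50 °C
Reagents that add atoms: none
Why: Acid-catalysed acetal exchange with methanol removes the one MOM group, methanol traps the formaldehyde equivalent, and the eight benzyl ethers stay in place.

Step 15
Reactants: 18 C6 phenol
Product: 19 the octabenzyl C6 trifluoromethanesulfonate
Conditions: Tf2O, pyridine, CH2Cl2, 0 °C
Reagents that add atoms: triflic anhydride, O=S(=O)(OS(=O)(=O)C(F)(F)F)C(F)(F)F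
Why: O-sulfonylation of the only free and unhindered phenol places the coupling handle at C6 after all steps that would have destroyed it.

Step 16
Reactants: 19 octabenzyl C6 triflate
Product: 20 3,5-dihydroxy-4-[(1S)-1-{4-[(1S)-1-(3,5-dihydroxyphenyl)-2-(4-hydroxyphenyl)ethyl]-3,5-dihydroxyphenyl}-2-(4-hydroxyphenyl)ethyl]phenyl trifluoromethanesulfonate (seco-octaphenol)
Conditions: BCl3, pentamethylbenzene, CH2Cl2, −78 °C; then H2O
Reagents that add atoms: none
Why: Lewis-acid debenzylation with a non-basic cation scavenger: BCl3 activates each aryl benzyl ether and pentamethylbenzene takes up the benzyl cation, so C-benzylation of the resorcinol rings is suppressed and the aryl triflate and both stereocentres are left alone at −78 °C.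

Step 17
Reactants: 20 seco-octaphenol C6 triflate
Product: 22 (2S,3S,2′S,3′S)-bis(trans-2,3-dihydrobenzofuran) hexaphenol C6 triflate, via bis(para-quinone methide) 21 (not isolated)
Conditions: DDQ (2.05 equiv, slow addition), THF (high dilution), 0 °C, argon
Reagents that add atoms: none
Why: DDQ takes a hydride equivalent from each CH2 group para to a free phenol and the phenolic proton is lost, which gives the para-quinone methides drawn in 21 (the two sites act independently, so one may close before the other is oxidised); a hydroxyl on C4/C7a (or C4′/C7a′) then adds to the exocyclic carbon and the 4-hydroxyphenyl ring is rearomatised. The closest known reaction type is the DDQ- or Ag2O-mediated oxidative cyclisation of 2-[2-(4-hydroxyphenyl)ethyl]phenols to 2-aryl-2,3-dihydrobenzofurans through para-quinone methides. The dihydrofuran ring of unit 1 (O1–C2–C3–C3a–C7a) and that of unit 2 (O1′–C2′–C3′–C3a′–C7a′) each close in the 5-exo-trig mode as an intramolecular oxa-Michael addition. C2 is controlled by C3 and C2′ by C3′, because the oxygen adds in the rotamer that holds the quinoid ring anti to the aryl group on the neighbouring carbon, and because the addition is reversible the more stable 2,3-trans isomers should prevail, that is (2S,3S,2′S,3′S). The step needs oxidation at C2–H and C2′–H only: the meta-dioxygenated rings have no quinone form, the triflate lowers the donor strength of the unit 1 ring, and the tertiary C3–H and C3′–H bonds, which could in principle leave through an ortho-quinone methide, are shielded and lie near the plane of their di-ortho-substituted rings, poorly aligned with the π system. The choice between the two flanking hydroxyls is no issue because rotation about C3–C3a (C3′–C3a′) interchanges them, and slow addition of only two equivalents of DDQ at 0 °C in dilute solution is meant to keep closure ahead of prototropic shift to the triarylethylene, intermolecular capture and further dehydrogenation to the benzofuran.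

Step 18
Reactants: 22 bis(dihydrobenzofuran) hexaphenol C6 triflate
Product: 23 the corresponding hexaacetate C6 triflate
Conditions: Ac2O, pyridine, DMAP (cat.), CH2Cl2, rt
Reagents that add atoms: acetic anhydride, CC(=O)OC(C)=O
Why: Exhaustive O-acetylation masks all six phenols, so no phenoxide can poison palladium or reopen a dihydrofuran ring by retro-oxa-Michael reaction in the hot basic coupling that follows.

Step 19
Reactants: 23 hexaacetate C6 triflate; 24 4-acetoxystyrene
Product: 25 the heptaacetate of the target (E-stilbene)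
Conditions: PdCl2(PPh3)2 (10 mol%), LiCl, Et3N, BHT (trace), DMF, 90 °C
Reagents that add atoms: none
Why: Mizoroki–Heck reaction: zerovalent palladium adds to the C6–OTf bond, chloride exchange gives the neutral aryl–palladium chloride that favours terminal arylation of the styrene, and syn insertion followed by syn β-hydride elimination gives the E-alkene.

Step 20
Reactants: 25 heptaacetate
Product: 26 target, (2S,3S)-3-[(2S,3S)-3-(3,5-dihydroxyphenyl)-4-hydroxy-2-(4-hydroxyphenyl)-2,3-dihydro-1-benzofuran-6-yl]-2-(4-hydroxyphenyl)-6-[(E)-2-(4-hydroxyphenyl)ethenyl]-2,3-dihydro-1-benzofuran-4-ol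
Conditions: K2CO3 (cat.), MeOH/THF, 0 °C to rt, argon; then AcOH to neutrality
Reagents that add atoms: none
Why: Base-catalysed (Zemplén-type) methanolysis removes the seven reactive aryl acetates without any Lewis or Brønsted acid, and the trans-dihydrofurans (the thermodynamic isomers) and the E-alkene should persist under these mild conditions.

**Compound list**

1 | 5,7-dihydroxycoumarin | O=c1ccc2c(O)cc(O)cc2o1 | starting material
2 | 5-hydroxy-7-(methoxymethoxy)-2H-chromen-2-one | O=c1ccc2c(O)cc(OCOC)cc2o1 | intermediate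
3 | 5-(benzyloxy)-7-(methoxymethoxy)-2H-chromen-2-one | O=c1ccc2c(OCc3ccccc3)cc(OCOC)cc2o1 | intermediate
4 | 5-(benzyloxy)-7-hydroxy-2H-chromen-2-one | O=c1ccc2c(OCc3ccccc3)cc(O)cc2o1 | intermediate
5 | 5-(benzyloxy)-2-oxo-2H-chromen-7-yl trifluoromethanesulfonate | O=c1ccc2c(OCc3ccccc3)cc(OS(=O)(=O)C(F)(F)F)cc2o1 | intermediate
6 | [3,5-bis(benzyloxy)phenyl]boronic acid | OB(O)c1cc(OCc2ccccc2)cc(OCc2ccccc2)c1 | starting material
7 | (4S)-5-(benzyloxy)-4-[3,5-bis(benzyloxy)phenyl]-2-oxochroman-7-yl trifluoromethanesulfonate | O=C1C[C@@H](c2cc(OCc3ccccc3)cc(OCc3ccccc3)c2)c2c(OCc3ccccc3)cc(OS(=O)(=O)C(F)(F)F)cc2O1 | intermediate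
8 | (4S)-5-(benzyloxy)-4-[3,5-bis(benzyloxy)phenyl]-7-(pinacolatoboryl)chroman-2-one | O=C1C[C@@H](c2cc(OCc3ccccc3)cc(OCc3ccccc3)c2)c2c(OCc3ccccc3)cc(B3OC(C)(C)C(C)(C)O3)cc2O1 | intermediate
9 | {(4S)-5-(benzyloxy)-4-[3,5-bis(benzyloxy)phenyl]-2-oxochroman-7-yl}boronic acid | O=C1C[C@@H](c2cc(OCc3ccccc3)cc(OCc3ccccc3)c2)c2c(OCc3ccccc3)cc(B(O)O)cc2O1 | intermediate
10 | (4S,4′S)-bis(chroman-2-one), 7-MOM ether | O=C1C[C@@H](c3cc(OCc5ccccc5)c4c(c3)OC(=O)C[C@H]4c3cc(OCc5ccccc5)cc(OCc5ccccc5)c3)c2c(OCc3ccccc3)cc(OCOC)cc2O1 | intermediate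
11 | (S,S)-dimethyl diester, hexabenzyl MOM ether | COCOc1cc(OCc2ccccc2)c(c(OCc2ccccc2)c1)[C@@H](CC(=O)OC)c1cc(OCc2ccccc2)c(c(OCc2ccccc2)c1)[C@@H](CC(=O)OC)c1cc(OCc2ccccc2)cc(OCc2ccccc2)c1 | intermediate
12 | (S,S)-diacid | COCOc1cc(OCc2ccccc2)c(c(OCc2ccccc2)c1)[C@@H](CC(=O)O)c1cc(OCc2ccccc2)c(c(OCc2ccccc2)c1)[C@@H](CC(=O)O)c1cc(OCc2ccccc2)cc(OCc2ccccc2)c1 | intermediate
13 | (S,S)-bis(N-hydroxyphthalimide) ester | COCOc1cc(OCc2ccccc2)c(c(OCc2ccccc2)c1)[C@@H](CC(=O)ON2C(=O)c3ccccc3C2=O)c1cc(OCc2ccccc2)c(c(OCc2ccccc2)c1)[C@@H](CC(=O)ON2C(=O)c3ccccc3C2=O)c1cc(OCc2ccccc2)cc(OCc2ccccc2)c1 | intermediate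
14 | 1-(benzyloxy)-4-bromobenzene | Brc1ccc(OCc2ccccc2)cc1 | starting material
15 | 4-(benzyloxy)phenylmagnesium bromide | Br[Mg]c1ccc(OCc2ccccc2)cc1 | intermediate (not isolated)
16 | 4-(benzyloxy)phenylzinc chloride | Cl[Zn]c1ccc(OCc2ccccc2)cc1 | intermediate
17 | (S,S)-octabenzyl seco-trimer core, C6 MOM ether | COCOc1cc(OCc2ccccc2)c(c(OCc2ccccc2)c1)[C@@H](Cc1ccc(OCc2ccccc2)cc1)c1cc(OCc2ccccc2)c(c(OCc2ccccc2)c1)[C@@H](Cc1ccc(OCc2ccccc2)cc1)c1cc(OCc2ccccc2)cc(OCc2ccccc2)c1 | intermediate
18 | (S,S)-octabenzyl seco-trimer core, C6 phenol | Oc1cc(OCc2ccccc2)c(c(OCc2ccccc2)c1)[C@@H](Cc1ccc(OCc2ccccc2)cc1)c1cc(OCc2ccccc2)c(c(OCc2ccccc2)c1)[C@@H](Cc1ccc(OCc2ccccc2)cc1)c1cc(OCc2ccccc2)cc(OCc2ccccc2)c1 | intermediate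
19 | (S,S)-octabenzyl seco-trimer core, C6 triflate | O=S(=O)(Oc1cc(OCc2ccccc2)c(c(OCc2ccccc2)c1)[C@@H](Cc1ccc(OCc2ccccc2)cc1)c1cc(OCc2ccccc2)c(c(OCc2ccccc2)c1)[C@@H](Cc1ccc(OCc2ccccc2)cc1)c1cc(OCc2ccccc2)cc(OCc2ccccc2)c1)C(F)(F)F | intermediate
20 | (S,S)-seco-octaphenol C6 triflate (key-step precursor) | O=S(=O)(Oc1cc(O)c(c(O)c1)[C@@H](Cc1ccc(O)cc1)c1cc(O)c(c(O)c1)[C@@H](Cc1ccc(O)cc1)c1cc(O)cc(O)c1)C(F)(F)F | intermediate
21 | bis(para-quinone methide) of 20 | O=S(=O)(Oc1cc(O)c(c(O)c1)[C@@H](C=C1C=CC(=O)C=C1)c1cc(O)c(c(O)c1)[C@@H](C=C1C=CC(=O)C=C1)c1cc(O)cc(O)c1)C(F)(F)F | intermediate (not isolated)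
22 | (2S,3S)-3-[(2S,3S)-3-(3,5-dihydroxyphenyl)-4-hydroxy-2-(4-hydroxyphenyl)-2,3-dihydro-1-benzofuran-6-yl]-4-hydroxy-2-(4-hydroxyphenyl)-2,3-dihydro-1-benzofuran-6-yl trifluoromethanesulfonate (key-step product) | O=S(=O)(Oc1cc(O)c2c(c1)O[C@H](c1ccc(O)cc1)[C@H]2c1cc(O)c2c(c1)O[C@H](c1ccc(O)cc1)[C@H]2c1cc(O)cc(O)c1)C(F)(F)F | intermediate
23 | hexaacetate of 22 | O=S(=O)(Oc1cc(OC(C)=O)c2c(c1)O[C@H](c1ccc(OC(C)=O)cc1)[C@H]2c1cc(OC(C)=O)c2c(c1)O[C@H](c1ccc(OC(C)=O)cc1)[C@H]2c1cc(OC(C)=O)cc(OC(C)=O)c1)C(F)(F)F | intermediate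
24 | 4-acetoxystyrene | CC(=O)Oc1ccc(C=C)cc1 | starting material
25 | heptaacetate of the target | CC(=O)Oc1ccc(/C=C/c2cc(OC(C)=O)c3c(c2)O[C@H](c2ccc(OC(C)=O)cc2)[C@H]3c2cc(OC(C)=O)c3c(c2)O[C@H](c2ccc(OC(C)=O)cc2)[C@H]3c2cc(OC(C)=O)cc(OC(C)=O)c2)cc1 | intermediate
26 | CNP0248228.2, (2S,3S,2′S,3′S) | Oc1ccc(/C=C/c2cc(O)c3c(c2)O[C@H](c2ccc(O)cc2)[C@H]3c2cc(O)c3c(c2)O[C@H](c2ccc(O)cc2)[C@H]3c2cc(O)cc(O)c2)cc1 | target

**Step count**

Total step count: 20. Longest linear sequence: 19 steps (1 to 26 through steps 1–11 and 13–20; step 12 is the side branch).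

**Steps most likely to fail**

**Step 17 (twofold oxidative cyclisation).**
- What may go wrong: hydrogen loss from C3–H or C3′–H through an ortho-quinone methide of a 2-alkylresorcinol ring, which erodes the stereocentres.
- Other failure processes are prototropic shift of a para-quinone methide to the triarylethylene, capture of a quinone methide by a phenol of another molecule, and further dehydrogenation of a closed ring to the benzofuran while oxidant is still present.
- Fallback: separate the C–H oxidation from the C–O ring closure. It sets out from 20 and comes back at 22.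
- DDQ (two equivalents) is used in MeOH/CH2Cl2 at low temperature. The solvent, present in vast excess, intercepts each quinone methide as it forms and gives the bis(benzylic methyl ether) F1 (epimers at C2 and C2′, of no consequence).
- F1 is freed from oxidant and hydroquinone. It is then ionised with catalytic camphorsulfonic acid in CH2Cl2/hexafluoroisopropanol at 0 °C.
- Both rings then close by acid-catalysed SN1-type etherification, a known way to 2-aryl-dihydrobenzofurans, under thermodynamic control and with no oxidant present, to give the trans,trans compound 22.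

**Step 13 (twofold decarboxylative arylation).**
- What may go wrong: the primary 2,2-diarylethyl radical may undergo a 1,2-aryl shift, or take a hydrogen atom from an ortho-benzyloxy CH2 group, before nickel captures it. Reaction at the second ester may also be incomplete.
- Fallback: bring the aryl group in by polar enolate chemistry and use the radical only to make a C–H bond at a stabilised benzylic position. It sets out from 11 and 14 and comes back at 17.
- Palladium-catalysed ester enolate α-arylation (LiHMDS, Pd(dba)2, P(t-Bu)3, toluene) of both ester arms of 11 with 14 gives the bis(α-aryl) dimethyl diester F2 (epimers at the α-carbons, later erased).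
- KOH in aqueous dioxane/MeOH at 90 °C gives the bis(α-aryl) diacid F3.
- N-hydroxyphthalimide and N,N′-diisopropylcarbodiimide give the bis(α-aryl) bis(N-hydroxyphthalimide) ester F4.
- Barton-type reductive decarboxylation (NiCl2·6H2O, 4,4′-di-tert-butyl-2,2′-bipyridine, Zn, PhSiH3, THF/DMF/iPrOH, 40 °C) replaces each carboxyl group by hydrogen through a secondary benzylic radical, which has no driving force to rearrange, and gives 17.

**Step 8 (second rhodium addition).**
- What may go wrong: hydrolysis of the aryl–rhodium intermediate, that is net protodeboronation of the valuable boronic acid, may outrun insertion of the electron-rich and peri-substituted C3=C4 bond of 3.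
- Fallback: raise the acceptor strength with an activating group that is exchanged afterwards. It sets out from 9 and 5 and comes back at 10.
- The same Rh(acac)(C2H4)2/(S)-SEGPHOS addition is run on the electron-poor triflate coumarin 5 (in excess), the acceptor class already used in step 5, to give the bis(chroman-2-one) C7 triflate F5.
- Et4NOH in aqueous dioxane at rt cleaves the S–O bond of the triflate. Both lactones open meanwhile and close again on acidification with dilute HCl. This gives the bis(chroman-2-one) C7 phenol F6.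
- MOMCl/iPr2NEt in CH2Cl2 then gives 10.

**Further compounds**

F1 | step 17 | bis(benzylic methyl ether) of 20 (C2 and C2′ as CH(OMe), C3 and C3′ as in 20) | O=S(=O)(Oc1cc(O)c(c(O)c1)[C@@H](C(OC)c1ccc(O)cc1)c1cc(O)c(c(O)c1)[C@@H](C(OC)c1ccc(O)cc1)c1cc(O)cc(O)c1)C(F)(F)F
F2 | step 13 | bis(α-aryl) dimethyl diester (α-[4-(benzyloxy)phenyl] on both ester arms of 11) | COCOc1cc(OCc2ccccc2)c(c(OCc2ccccc2)c1)[C@@H](C(C(=O)OC)c1ccc(OCc2ccccc2)cc1)c1cc(OCc2ccccc2)c(c(OCc2ccccc2)c1)[C@@H](C(C(=O)OC)c1ccc(OCc2ccccc2)cc1)c1cc(OCc2ccccc2)cc(OCc2ccccc2)c1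
F3 | step 13 | bis(α-aryl) diacid | COCOc1cc(OCc2ccccc2)c(c(OCc2ccccc2)c1)[C@@H](C(C(=O)O)c1ccc(OCc2ccccc2)cc1)c1cc(OCc2ccccc2)c(c(OCc2ccccc2)c1)[C@@H](C(C(=O)O)c1ccc(OCc2ccccc2)cc1)c1cc(OCc2ccccc2)cc(OCc2ccccc2)c1
F4 | step 13 | bis(α-aryl) bis(N-hydroxyphthalimide) ester | COCOc1cc(OCc2ccccc2)c(c(OCc2ccccc2)c1)[C@@H](C(C(=O)ON2C(=O)c3ccccc3C2=O)c1ccc(OCc2ccccc2)cc1)c1cc(OCc2ccccc2)c(c(OCc2ccccc2)c1)[C@@H](C(C(=O)ON2C(=O)c3ccccc3C2=O)c1ccc(OCc2ccccc2)cc1)c1cc(OCc2ccccc2)cc(OCc2ccccc2)c1
F5 | step 8 | (4S,4′S)-bis(chroman-2-one) C7 triflate | O=C1C[C@@H](c3cc(OCc5ccccc5)c4c(c3)OC(=O)C[C@H]4c3cc(OCc5ccccc5)cc(OCc5ccccc5)c3)c2c(OCc3ccccc3)cc(OS(=O)(=O)C(F)(F)F)cc2O1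
F6 | step 8 | (4S,4′S)-bis(chroman-2-one) C7 phenol | O=C1C[C@@H](c3cc(OCc5ccccc5)c4c(c3)OC(=O)C[C@H]4c3cc(OCc5ccccc5)cc(OCc5ccccc5)c3)c2c(OCc3ccccc3)cc(O)cc2O1
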